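**Slow links.** Links come slowly in both earlier runs. At 3.00 h the noon run held 29.2% links, more than the 16.5% of the richer midnight run.

the same everywhere: gas 110 mM (held)

| flask | first end groups | remark | time |
|---|---|---|---|
| noon | 0.011 M | run made earlier |  |
| midnight | 0.28 M | run made earlier |  |
| north | 0.0080 M |  | 4.0 h |
| north-east | 0.020 M |  | 4.0 h |
| west | 0.060 M |  | 4.0 h |
| north-west | 0.20 M |  | 4.0 h |

| run | time / h | links / % | first end groups / % |
|---|---|---|---|
| noon | 0.167 | 1.1 | 95.5 |
| noon | 0.417 | 1.3 | 88.4 |
| noon | 0.833 | 3.0 | 77.3 |
| noon | 1.33 | 10.6 | 65.0 |
| noon | 1.50 | 11.5 | 62.1 |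
| noon | 2.00 | 18.8 | 52.1 |
| noon | 3.00 | 29.2 | 38.8 |
| midnight | 0.417 | 0.9 | 88.4 |
| midnight | 0.833 | 3.1 | 79.1 |
| midnight | 1.33 | 6.7 | 66.9 |
| midnight | 1.50 | 8.4 | 64.0 |
| midnight | 2.00 | 9.7 | 57.4 |
| midnight | 2.50 | 12.3 | 50.4 |
| midnight | 3.00 | 16.5 | 46.5 |

(readings scatter by 1 percentage point)

- the earlier runs were read with a standard deviation of 1 percentage point
- at the start none of the gas is in solution
- a reading or a percentage of links counts all its forms, free or not
- the concentration of links that is asked is that of its free form alone
- "hardly changes" means that all values lie within two and a half points (for a concentration: within two and a half percent of the largest)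
- a reading of first end groups is of its free form alone

1. [links] (only what is free in solution) at the end for north, north-east, west, north-west, in this order
2. the course of these numbers from the first flask to the last (rises, then falls / rises all the way / hardly changes / falls all the way / falls, then rises)

**The ledger.** We book first end groups, the limiting reagent. Of the noon charge at 3.00 h, 38.8% stands free, 29.2% is links, and 32.0% is unread. In the midnight run the entries are 46.5%, 16.5% and 37.0%. The link entry differs most between the runs: their ratio reads 0.565.

**The crossing.** We let the link share fall with charge c as a factor 1/(1 + c/c×). From the two runs at 3.00 h, c× reads 0.338 M, the crossing charge, where the factor is 0.5. In this factor, links in M follow the charge well below c×. The largest of the four charges stands below c×.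

**Our reckoning.** Continuing the last noon hour to 4.0 h gives 39.6% links at the noon charge. The factor, carried unchanged to that time as our estimate, gives 0.003195 M for north and 0.0514 M for north-west, bound forms still counted. So the row rises, but less than in proportion.

**The forecast.** It gives 0.0031 M, 0.0075 M, 0.02 M and 0.045 M, and says rises all the way. Its top value is lower than ours: “I take a little off for bound forms”.

**The flasks.** Free links end at 0.00333 M, 0.00804 M, 0.0214 M and 0.0475 M, and the course rises all the way.

    first end groups ⇌ dormant form (K = 0.860, k = 0.269 h⁻¹)
    first end groups + links ⇌ idle adduct, settled at all times (K = 2.10 M⁻¹)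
    first end groups + second end groups → links (k = 5.51 M⁻¹ h⁻¹)
    gas ⇌ second end groups, rate k4*(csat - [second end groups]) (kL = 0.263 h⁻¹)

**What stood.** Links, bound form counted, stand in north-west at 0.652 of their share in north, where c× gives 0.643; for west the simulated ratio is 0.884 and c× gives 0.870. In north at 4.00 h, second end groups are made 12.7 times as fast as they are used, each step taken net, and they stand at 0.0694 M. In north-west at 4.00 h they stand at 0.0365 M, and their use coefficient, the link-making rate constant times free first end groups, is 0.396 h⁻¹, larger than the gas transfer coefficient of 0.263 h⁻¹.

The numbers in the tables stem from a simulated flask from invented constants; scatter was added.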